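Assumption: decalin carbons are numbered as in hexahydronaphthalene (C1–C8a) and the chain as C1′ (ester carbon) to C8′ (CH2 on decalin C2), so the dioxane carbons are C3′ and C6′; stereocentres that are erased later are drawn undefined.

**Retrosynthetic overview**
1. Key C–C bond C2′–C3′: intermolecular Evans syn-aldol of propionimide 26 with oxetane aldehyde 25, which sets C2′ and C3′.
2. 1,2-Dioxane: perhydrolysis of the oxetane (inversion at C6′, stereocentre from Sharpless epoxidation of geraniol), then 6-exo SN2 of the tertiary hydroperoxide on the C3′ mesylate (inversion).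
3. Decalin from (S)-carvone (ring B and C8a): gem-dimethyl acyl side chain, intramolecular Michael closes ring A cis, Kabalka transposition places C5=C6, then the enol triflate.
4. Ring order: ring B (chiral pool), ring A, dioxane (made separately); the C8′–C2 bond is closed last by B-alkyl Suzuki coupling.

**Decalin branch**

Step 1
Reactants: 1 (S)-(+)-carvone
Product: 2 (1S,5S)-2-methyl-5-(prop-1-en-2-yl)cyclohex-2-en-1-ol (cis-carveol)
Conditions: NaBH4, CeCl3·7H2O, MeOH, 0 °C
Reagents that add atoms: none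
Why: Luche 1,2-reduction masks the enone as the cis allylic alcohol (hydride anti to the isopropenyl group); this carbinol centre is temporary and is oxidised back in step 8.

Step 2
Reactants: 2 cis-carveol
Product: 3 tert-butyl(dimethyl){[(1S,5S)-2-methyl-5-(prop-1-en-2-yl)cyclohex-2-en-1-yl]oxy}silane
Conditions: TBSCl, imidazole, DMF, rt
Reagents that add atoms: tert-butyldimethylsilyl chloride, CC(C)(C)[Si](C)(C)Cl
Why: Standard silylation protects the allylic alcohol against the base and Grignard steps that follow.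

Step 3
Reactants: 3 carveol TBS ether
Product: 5 2-[(1S,5S)-5-{[tert-butyl(dimethyl)silyl]oxy}-4-methylcyclohex-3-en-1-yl]propan-1-ol (C2 epimers), via alkylborane 4 (not isolated)
Conditions: 9-BBN, THF, 0 °C to rt; then NaOH, 30% H2O2, 0 °C to rt
Reagents that add atoms: hydrogen peroxide, OO
Why: Anti-Markovnikov hydroboration–oxidation with 9-BBN takes only the 1,1-disubstituted alkene; the new CH(CH3) centre forms as a mixture and becomes quaternary in step 5.

Step 4
Reactants: 5 primary alcohol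
Product: 6 2-[(1S,5S)-5-{[tert-butyl(dimethyl)silyl]oxy}-4-methylcyclohex-3-en-1-yl]propanal (C2 epimers)
Conditions: Dess–Martin periodinane, CH2Cl2, rt
Reagents that add atoms: none
Why: Dess–Martin oxidation gives the aldehyde without touching the silyl ether or the ring alkene.

Step 5
Reactants: 6 aldehyde
Product: 8 2-[(1S,5S)-5-{[tert-butyl(dimethyl)silyl]oxy}-4-methylcyclohex-3-en-1-yl]-2-methylpropanal, via potassium enolate 7 (not isolated)
Conditions: KOtBu, THF, 0 °C; then MeI, 0 °C to rt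
Reagents that add atoms: iodomethane, CI
Why: C-methylation of the enolate of an α-branched aldehyde (only one α-H) builds the gem-dimethyl quaternary carbon C1.

Step 6
Reactants: 8 quaternary aldehyde
Product: 9 4-[(1S,5S)-5-{[tert-butyl(dimethyl)silyl]oxy}-4-methylcyclohex-3-en-1-yl]-2,4-dimethylpent-1-en-3-ol (C3 epimers)
Conditions: isopropenylmagnesium bromide, THF, −78 to 0 °C; aq. NH4Cl
Reagents that add atoms: isopropenylmagnesium bromide, CC(=C)[Mg]Br
Why: Grignard 1,2-addition to a non-enolisable aldehyde brings in C3, C4 and the C3 methyl; the carbinol epimers converge in step 8.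

Step 7
Reactants: 9 silyl ether
Product: 10 (1S,5S)-5-(3-hydroxy-2,4-dimethylpent-4-en-2-yl)-2-methylcyclohex-2-en-1-ol (side-chain carbinol epimers)
Conditions: TBAF, THF, rt
Reagents that add atoms: none
Why: Fluoride desilylation frees the ring allylic alcohol so that both carbinols can be oxidised together.

Step 8
Reactants: 10 diol
Product: 11 (5S)-5-(2,4-dimethyl-3-oxopent-4-en-2-yl)-2-methylcyclohex-2-en-1-one
Conditions: Dess–Martin periodinane (3 equiv), CH2Cl2, rt
Reagents that add atoms: none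
Why: Double Dess–Martin oxidation of the two allylic alcohols restores the carvone-type enone and creates the isopropenyl ketone acceptor.

Step 9
Reactants: 11 enedione
Product: 13 (4aS,8aS)-1,1,3,6-tetramethyl-3,4,4a,8a-tetrahydronaphthalene-2,5(1H,8H)-dione (cis-fused; C3 epimers), via lithium dienolate 12 (not isolated)
Conditions: LiHMDS, THF, −78 to −30 °C; AcOH quench at −78 °C
Reagents that add atoms: none
Why: The kinetic α′-enolate undergoes a 6-endo-trig intramolecular Michael addition to the terminal CH2 of the isopropenyl ketone; the tether sits axial on C8a and the bond forms on the same face, giving the cis ring fusion (C4a set relative to the carvone-derived C8a).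

Step 10
Reactants: 13 bicyclic enedione
Product: 14 C5 tosylhydrazone of 13 [(4aS,8aS)-5-(2-tosylhydrazinylidene)-1,1,3,6-tetramethyl-3,4,4a,5,8,8a-hexahydronaphthalen-2(1H)-one]
Conditions: TsNHNH2, PPTS (cat.), EtOH, rt to 40 °C
Reagents that add atoms: p-toluenesulfonyl hydrazide, Cc1ccc(cc1)S(=O)(=O)NN
Why: Hydrazone condensation occurs only at the enone carbonyl, because the C2 ketone is flanked by a quaternary and a tertiary carbon.

Step 11
Reactants: 14 tosylhydrazone
Product: 16 (4aR,8aS)-1,1,3,6-tetramethyl-3,4,4a,7,8,8a-hexahydronaphthalen-2(1H)-one (C3 epimers), via allylic diazene 15 (not isolated)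
Conditions: catecholborane, CHCl3, 0 °C; then NaOAc·3H2O, reflux
Reagents that add atoms: none
Why: Kabalka reductive 1,3-transposition (hydride to C=N, sulfinate loss, retro-ene loss of N2) moves the alkene to C5=C6 and leaves C4a and C8a untouched.

Step 12
Reactants: 16 ketone
Product: 18 (4aR,8aS)-1,1,3,6-tetramethyl-1,4,4a,7,8,8a-hexahydronaphthalen-2-yl trifluoromethanesulfonate, via potassium enolate 17 (not isolated)
Conditions: KHMDS, THF, −78 °C; then PhNTf2, −78 to 0 °C
Reagents that add atoms: N-phenylbis(trifluoromethanesulfonimide), FC(F)(F)S(=O)(=O)N(c1ccccc1)S(=O)(=O)C(F)(F)F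
Why: C3 is the only enolisable position, so O-triflation gives the tetrasubstituted enol triflate regiospecifically and erases the C3 epimers.

**Dioxane branch**

Step 13
Reactants: 19 geraniol
Product: 20 [(2R,3R)-3-methyl-3-(4-methylpent-3-en-1-yl)oxiran-2-yl]methanol
Conditions: Ti(OiPr)4 (5 mol %), D-(−)-diethyl tartrate (7 mol %), TBHP, 4 Å MS, CH2Cl2, −20 °C
Reagents that add atoms: tert-butyl hydroperoxide, CC(C)(C)OO
Why: Sharpless asymmetric epoxidation with the D-tartrate gives the (2R,3R)-epoxide and so fixes the oxygenated quaternary carbon that becomes C6′.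

Step 14
Reactants: 20 epoxy alcohol
Product: 21 (3R)-3,7-dimethyloct-6-ene-1,3-diol
Conditions: Red-Al, THF, 0 °C to rt
Reagents that add atoms: none
Why: The aluminium alkoxide delivers hydride intramolecularly to C2, giving the 1,3-diol; the C3–O bond is not broken.

Step 15
Reactants: 21 diol
Product: 22 (3R)-3-hydroxy-3,7-dimethyloct-6-en-1-yl 4-methylbenzenesulfonate
Conditions: TsCl, Et3N, DMAP (cat.), CH2Cl2, 0 °C
Reagents that add atoms: p-toluenesulfonyl chloride, Cc1ccc(cc1)S(Cl)(=O)=O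
Why: The primary alcohol is sulfonylated selectively over the tertiary one.

Step 16
Reactants: 22 monotosylate
Product: 23 (2R)-2-methyl-2-(4-methylpent-3-en-1-yl)oxetane
Conditions: KOtBu, THF, 0 °C to rt
Reagents that add atoms: none
Why: 4-exo-tet Williamson closure by the tertiary alkoxide forms the oxetane with retention at the stereocentre, since its C–O bond is not involved.

Step 17
Reactants: 23 oxetane
Product: 25 3-[(2R)-2-methyloxetan-2-yl]propanal, via secondary ozonide 24 (not isolated)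
Conditions: O3, CH2Cl2, −78 °C; then Me2S, −78 °C to rt
Reagents that add atoms: ozone, [O-][O+]=O
Why: Ozonolysis cleaves the only alkene to release the C3′ aldehyde; the oxetane is inert to ozone.

Step 18
Reactants: 25 oxetane aldehyde; 26 (4R)-4-benzyl-3-propanoyl-1,3-oxazolidin-2-one
Product: 28 (4R)-4-benzyl-3-{(2R,3S)-3-hydroxy-2-methyl-5-[(2R)-2-methyloxetan-2-yl]pentanoyl}-1,3-oxazolidin-2-one, via Z boron enolate 27 (not isolated)
Conditions: 26, Bu2BOTf, iPr2NEt, CH2Cl2, −78 to 0 °C; then 25, −78 to 0 °C; pH 7 buffer, MeOH, H2O2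
Reagents that add atoms: none
Why: Key fragment union by Evans syn-aldol: the Z-boron enolate reacts through a Zimmerman–Traxler chair on the face away from the benzyl group of the (R)-auxiliary, giving the (2R,3S) syn adduct (C2′ and C3′).

Step 19
Reactants: 28 aldol adduct
Product: 29 (2S,3S)-2-methyl-5-[(2R)-2-methyloxetan-2-yl]pentane-1,3-diol
Conditions: LiBH4, MeOH (1 equiv), THF, 0 °C
Reagents that add atoms: none
Why: Reductive removal of the auxiliary gives the primary alcohol, so that no carbonyl sits β to the later leaving group; no stereocentre is touched.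

Step 20
Reactants: 29 diol
Product: 30 (2S,3S)-1-{[tert-butyl(diphenyl)silyl]oxy}-2-methyl-5-[(2R)-2-methyloxetan-2-yl]pentan-3-ol
Conditions: TBDPSCl, imidazole, CH2Cl2, 0 °C
Reagents that add atoms: tert-butyldiphenylsilyl chloride, CC(C)(C)[Si](Cl)(c1ccccc1)c1ccccc1
Why: The bulky silyl chloride reacts at the primary hydroxyl only; TBDPS survives the acidic and basic steps ahead.

Step 21
Reactants: 30 secondary alcohol
Product: 31 (2S,3S)-1-{[tert-butyl(diphenyl)silyl]oxy}-2-methyl-5-[(2R)-2-methyloxetan-2-yl]pentan-3-yl methanesulfonate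
Conditions: MsCl, Et3N, CH2Cl2, 0 °C
Reagents that add atoms: methanesulfonyl chloride, CS(Cl)(=O)=O
Why: O-sulfonylation activates C3′ with retention, setting up the later inversion.

Step 22
Reactants: 31 oxetane mesylate
Product: 32 (2S,3S,6S)-1-{[tert-butyl(diphenyl)silyl]oxy}-6-hydroperoxy-8-hydroxy-2,6-dimethyloctan-3-yl methanesulfonate
Conditions: anhydrous H2O2 in Et2O (10 equiv), TMSOTf (20 mol %), −78 to 0 °C
Reagents that add atoms: hydrogen peroxide, OO
Why: Lewis-acid-promoted perhydrolysis of the 2,2-dialkyl oxetane takes place at the tertiary carbon in an SN2-like manner with inversion, installing the C6′–OOH stereocentre and freeing the C8′ alcohol.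

Step 23
Reactants: 32 hydroperoxy mesylate
Product: 33 tert-butyl{(2S)-2-[(3R,6S)-6-(2-hydroxyethyl)-6-methyl-1,2-dioxan-3-yl]propoxy}diphenylsilane
Conditions: KOtBu (1.05 equiv), 18-crown-6, THF, 0 °C
Reagents that add atoms: none
Why: The peroxy anion displaces the secondary mesylate in a 6-exo-tet SN2 reaction with inversion at C3′, which turns the syn aldol pattern into the required anti C2′/C3′ relationship and closes the dioxane.

Step 24
Reactants: 33 dioxane alcohol
Product: 34 tert-butyl{(2S)-2-[(3R,6S)-6-(2-iodoethyl)-6-methyl-1,2-dioxan-3-yl]propoxy}diphenylsilane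
Conditions: PPh3, I2, imidazole, CH2Cl2, 0 °C to rt (PPh3 and I2 premixed)
Reagents that add atoms: iodine, II
Why: Appel-type iodination of the primary alcohol; premixed Ph3PI2 leaves no free phosphine to attack the O–O bond.

Step 25
Reactants: 34 iodide
Product: 35 tert-butyl{(2S)-2-[(3R,6S)-6-ethenyl-6-methyl-1,2-dioxan-3-yl]propoxy}diphenylsilane
Conditions: KOtBu, THF, 0 °C
Reagents that add atoms: none
Why: E2 elimination with the bulky base gives the vinyl group; the dioxane already tolerated this base in step 23.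

Step 26
Reactants: 35 silyl ether
Product: 36 (2S)-2-[(3R,6S)-6-ethenyl-6-methyl-1,2-dioxan-3-yl]propan-1-ol
Conditions: TBAF, AcOH (1:1), THF, 0 °C to rt
Reagents that add atoms: none
Why: Buffered fluoride removes the silyl group without base-induced peroxide fragmentation.

Step 27
Reactants: 36 primary alcohol
Product: 37 (2R)-2-[(3R,6S)-6-ethenyl-6-methyl-1,2-dioxan-3-yl]propanoic acid
Conditions: TEMPO (cat.), PhI(OAc)2 (2.2 equiv), MeCN/H2O, rt
Reagents that add atoms: water, O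
Why: TEMPO/PhI(OAc)2 oxidation goes through the aldehyde hydrate to the acid under near-neutral conditions that spare the peroxide, the alkene and the α-stereocentre.

Step 28
Reactants: 37 acid
Product: 38 methyl (2R)-2-[(3R,6S)-6-ethenyl-6-methyl-1,2-dioxan-3-yl]propanoate
Conditions: TMSCHN2, MeOH/toluene, 0 °C
Reagents that add atoms: trimethylsilyldiazomethane, C[Si](C)(C)C=[N+]=[N-]
Why: Mild methyl esterification without base, so C2′ is not epimerised.

**Fragment coupling**

Step 29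
Reactants: 38 vinyl dioxane ester; 18 decalin enol triflate
Product: 40 methyl (2R)-2-[(3R,6R)-6-methyl-6-{2-[(4aR,8aS)-1,1,3,6-tetramethyl-1,4,4a,7,8,8a-hexahydronaphthalen-2-yl]ethyl}-1,2-dioxan-3-yl]propanoate, via alkylborane 39 (not isolated)
Conditions: 9-BBN, THF, 0 °C to rt; then 18, PdCl2(dppf) (10 mol %), AsPh3 (10 mol %), Cs2CO3, DMF/H2O, rt to 45 °C
Reagents that add atoms: none
Why: Anti-Markovnikov hydroboration of the vinyl group followed by B-alkyl Suzuki–Miyaura coupling with the enol triflate forms the C8′–C2 bond without touching any stereocentre or the ester.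

**Compound list**

1 | (S)-(+)-carvone, (5S)-2-methyl-5-(prop-1-en-2-yl)cyclohex-2-en-1-one | CC1=CC[C@@H](CC1=O)C(C)=C | starting material
2 | (1S,5S)-2-methyl-5-(prop-1-en-2-yl)cyclohex-2-en-1-ol | CC1=CC[C@@H](C[C@@H]1O)C(C)=C | intermediate
3 | tert-butyl(dimethyl){[(1S,5S)-2-methyl-5-(prop-1-en-2-yl)cyclohex-2-en-1-yl]oxy}silane | CC1=CC[C@@H](C[C@@H]1O[Si](C)(C)C(C)(C)C)C(C)=C | intermediate
4 | B-alkyl-9-BBN adduct of 3 (boron on the former isopropenyl CH2) | CC1=CC[C@@H](C[C@@H]1O[Si](C)(C)C(C)(C)C)C(C)CB2C3CCCC2CCC3 | intermediate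
5 | 2-[(1S,5S)-5-{[tert-butyl(dimethyl)silyl]oxy}-4-methylcyclohex-3-en-1-yl]propan-1-ol (C2 epimers) | CC1=CC[C@@H](C[C@@H]1O[Si](C)(C)C(C)(C)C)C(C)CO | intermediate
6 | 2-[(1S,5S)-5-{[tert-butyl(dimethyl)silyl]oxy}-4-methylcyclohex-3-en-1-yl]propanal (C2 epimers) | CC1=CC[C@@H](C[C@@H]1O[Si](C)(C)C(C)(C)C)C(C)C=O | intermediate
7 | potassium enolate of 6 | CC1=CC[C@@H](C[C@@H]1O[Si](C)(C)C(C)(C)C)C(C)=C[O-].[K+] | intermediate
8 | 2-[(1S,5S)-5-{[tert-butyl(dimethyl)silyl]oxy}-4-methylcyclohex-3-en-1-yl]-2-methylpropanal | CC1=CC[C@@H](C[C@@H]1O[Si](C)(C)C(C)(C)C)C(C)(C)C=O | intermediate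
9 | 4-[(1S,5S)-5-{[tert-butyl(dimethyl)silyl]oxy}-4-methylcyclohex-3-en-1-yl]-2,4-dimethylpent-1-en-3-ol (C3 epimers) | CC1=CC[C@@H](C[C@@H]1O[Si](C)(C)C(C)(C)C)C(C)(C)C(O)C(C)=C | intermediate
10 | (1S,5S)-5-(3-hydroxy-2,4-dimethylpent-4-en-2-yl)-2-methylcyclohex-2-en-1-ol (carbinol epimers) | CC1=CC[C@@H](C[C@@H]1O)C(C)(C)C(O)C(C)=C | intermediate
11 | (5S)-5-(2,4-dimethyl-3-oxopent-4-en-2-yl)-2-methylcyclohex-2-en-1-one | CC1=CC[C@@H](CC1=O)C(C)(C)C(=O)C(C)=C | intermediate
12 | lithium cross-conjugated dienolate of 11 (O on C1, C1=C6) | CC1=CC[C@@H](C=C1[O-])C(C)(C)C(=O)C(C)=C.[Li+] | intermediate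
13 | (4aS,8aS)-1,1,3,6-tetramethyl-3,4,4a,8a-tetrahydronaphthalene-2,5(1H,8H)-dione (cis-fused; C3 epimers) | CC1=CC[C@H]2[C@@H](C1=O)CC(C)C(=O)C2(C)C | intermediate
14 | C5 tosylhydrazone of 13 | CC1=CC[C@H]2[C@@H](C1=NNS(=O)(=O)c3ccc(C)cc3)CC(C)C(=O)C2(C)C | intermediate
15 | allylic diazene (C5–N=NH) from 14 | CC1=CC[C@H]2[C@@H](C1N=N)CC(C)C(=O)C2(C)C | intermediate
16 | (4aR,8aS)-1,1,3,6-tetramethyl-3,4,4a,7,8,8a-hexahydronaphthalen-2(1H)-one (C3 epimers) | CC1C[C@@H]2C=C(C)CC[C@@H]2C(C)(C)C1=O | intermediate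
17 | potassium enolate of 16 | [K+].[O-]C1=C(C)C[C@@H]2C=C(C)CC[C@@H]2C1(C)C | intermediate
18 | (4aR,8aS)-1,1,3,6-tetramethyl-1,4,4a,7,8,8a-hexahydronaphthalen-2-yl trifluoromethanesulfonate | FC(F)(F)S(=O)(=O)OC1=C(C)C[C@@H]2C=C(C)CC[C@@H]2C1(C)C | intermediate
19 | geraniol, (2E)-3,7-dimethylocta-2,6-dien-1-ol | CC(C)=CCC/C(C)=C/CO | starting material
20 | [(2R,3R)-3-methyl-3-(4-methylpent-3-en-1-yl)oxiran-2-yl]methanol | CC(C)=CCC[C@@]1(C)O[C@@H]1CO | intermediate
21 | (3R)-3,7-dimethyloct-6-ene-1,3-diol | CC(C)=CCC[C@@](C)(O)CCO | intermediate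
22 | (3R)-3-hydroxy-3,7-dimethyloct-6-en-1-yl 4-methylbenzenesulfonate | CC(C)=CCC[C@@](C)(O)CCOS(=O)(=O)c1ccc(C)cc1 | intermediate
23 | (2R)-2-methyl-2-(4-methylpent-3-en-1-yl)oxetane | CC(C)=CCC[C@]1(C)CCO1 | intermediate
24 | secondary ozonide (1,2,4-trioxolane) of 23 | CC1(C)OOC(CC[C@]2(C)CCO2)O1 | intermediate
25 | 3-[(2R)-2-methyloxetan-2-yl]propanal | O=CCC[C@]1(C)CCO1 | intermediate
26 | (4R)-4-benzyl-3-propanoyl-1,3-oxazolidin-2-one | CCC(=O)N1[C@H](Cc2ccccc2)COC1=O | starting material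
27 | (Z)-dibutylboron enolate of 26 | C/C=C(\OB(CCCC)CCCC)N1[C@H](Cc2ccccc2)COC1=O | intermediate
28 | (4R)-4-benzyl-3-{(2R,3S)-3-hydroxy-2-methyl-5-[(2R)-2-methyloxetan-2-yl]pentanoyl}-1,3-oxazolidin-2-one | C[C@H]([C@@H](O)CC[C@]1(C)CCO1)C(=O)N2[C@H](Cc3ccccc3)COC2=O | intermediate
29 | (2S,3S)-2-methyl-5-[(2R)-2-methyloxetan-2-yl]pentane-1,3-diol | C[C@H]([C@@H](O)CC[C@]1(C)CCO1)CO | intermediate
30 | (2S,3S)-1-{[tert-butyl(diphenyl)silyl]oxy}-2-methyl-5-[(2R)-2-methyloxetan-2-yl]pentan-3-ol | C[C@H]([C@@H](O)CC[C@]1(C)CCO1)CO[Si](c2ccccc2)(c3ccccc3)C(C)(C)C | intermediate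
31 | (2S,3S)-1-{[tert-butyl(diphenyl)silyl]oxy}-2-methyl-5-[(2R)-2-methyloxetan-2-yl]pentan-3-yl methanesulfonate | C[C@H]([C@@H](OS(C)(=O)=O)CC[C@]1(C)CCO1)CO[Si](c2ccccc2)(c3ccccc3)C(C)(C)C | intermediate
32 | (2S,3S,6S)-1-{[tert-butyl(diphenyl)silyl]oxy}-6-hydroperoxy-8-hydroxy-2,6-dimethyloctan-3-yl methanesulfonate | C[C@H]([C@@H](OS(C)(=O)=O)CC[C@](C)(OO)CCO)CO[Si](c1ccccc1)(c2ccccc2)C(C)(C)C | intermediate
33 | tert-butyl{(2S)-2-[(3R,6S)-6-(2-hydroxyethyl)-6-methyl-1,2-dioxan-3-yl]propoxy}diphenylsilane | CC(C)(C)[Si](c1ccccc1)(c2ccccc2)OC[C@H](C)[C@H]3CC[C@@](C)(CCO)OO3 | intermediate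
34 | tert-butyl{(2S)-2-[(3R,6S)-6-(2-iodoethyl)-6-methyl-1,2-dioxan-3-yl]propoxy}diphenylsilane | CC(C)(C)[Si](c1ccccc1)(c2ccccc2)OC[C@H](C)[C@H]3CC[C@@](C)(CCI)OO3 | intermediate
35 | tert-butyl{(2S)-2-[(3R,6S)-6-ethenyl-6-methyl-1,2-dioxan-3-yl]propoxy}diphenylsilane | CC(C)(C)[Si](c1ccccc1)(c2ccccc2)OC[C@H](C)[C@H]3CC[C@@](C)(C=C)OO3 | intermediate
36 | (2S)-2-[(3R,6S)-6-ethenyl-6-methyl-1,2-dioxan-3-yl]propan-1-ol | OC[C@H](C)[C@H]1CC[C@@](C)(C=C)OO1 | intermediate
37 | (2R)-2-[(3R,6S)-6-ethenyl-6-methyl-1,2-dioxan-3-yl]propanoic acid | OC(=O)[C@H](C)[C@H]1CC[C@@](C)(C=C)OO1 | intermediate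
38 | methyl (2R)-2-[(3R,6S)-6-ethenyl-6-methyl-1,2-dioxan-3-yl]propanoate | COC(=O)[C@H](C)[C@H]1CC[C@@](C)(C=C)OO1 | intermediate
39 | B-alkyl-9-BBN adduct of 38 (boron on C8′) | COC(=O)[C@H](C)[C@H]1CC[C@@](C)(CCB2C3CCCC2CCC3)OO1 | intermediate
40 | methyl (2R)-2-[(3R,6R)-6-methyl-6-{2-[(4aR,8aS)-1,1,3,6-tetramethyl-1,4,4a,7,8,8a-hexahydronaphthalen-2-yl]ethyl}-1,2-dioxan-3-yl]propanoate | COC(=O)[C@H](C)[C@H]1CC[C@@](C)(CCC2=C(C)C[C@@H]3C=C(C)CC[C@@H]3C2(C)C)OO1 | target

**Totals**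
Total step count: 29.
Longest linear sequence: 17 steps (steps 13–29, geraniol to target). The decalin branch (steps 1–12) joins at step 29.

**Steps most likely to fail, with fallbacks**

Step 9 (cis-selective ring-A Michael closure; risk of trans product or C4a epimerisation under base). The fallback sets out from 11 and comes back at 13. The kinetic enolate is trapped (LDA, TMSCl, THF, −78 °C) as trimethyl{[(3S)-3-(2,4-dimethyl-3-oxopent-4-en-2-yl)-6-methylcyclohexa-1,5-dien-1-yl]oxy}silane F1. Ring A is then closed by a base-free Lewis-acid Mukaiyama–Michael reaction (TiCl4, CH2Cl2, −78 °C; aqueous work-up), which cannot equilibrate the ring fusion and delivers 13.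

Step 22 (regio- and stereospecific perhydrolysis of the oxetane next to a mesylate). The fallback reverses the order of the two C–O bond formations; it sets out from 31 and comes back at 33. The secondary mesylate is displaced first with inversion (50% H2O2, KOH, MeOH/THF, 0 °C to rt) to give tert-butyl{[(2S,3R)-3-hydroperoxy-2-methyl-5-[(2R)-2-methyloxetan-2-yl]pentyl]oxy}diphenylsilane F2. The tethered hydroperoxide then opens the oxetane at its tertiary carbon in a Lewis-acid-promoted 6-exo cyclisation (TMSOTf cat., CH2Cl2, −78 to 0 °C) with inversion, which gives 33 directly.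

Step 29 (B-alkyl Suzuki coupling on a hindered tetrasubstituted enol triflate in the presence of the O–O bond). The fallback is an olefination–diimide sequence that sets out from 38 and 18 and comes back at 40.
- Ozonolysis of the vinyl group of 38 (O3, CH2Cl2, −78 °C; Me2S) gives methyl (2R)-2-[(3R,6S)-6-formyl-6-methyl-1,2-dioxan-3-yl]propanoate F3.
- 18 is carbonylated (Pd(OAc)2, dppp, CO, MeOH, Et3N, DMF, 60 °C) to methyl (4aR,8aS)-1,1,3,6-tetramethyl-1,4,4a,7,8,8a-hexahydronaphthalene-2-carboxylate F4.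
- F4 is reduced (DIBAL-H, CH2Cl2, −78 °C) to [(4aR,8aS)-1,1,3,6-tetramethyl-1,4,4a,7,8,8a-hexahydronaphthalen-2-yl]methanol F5.
- F5 is converted (PPh3·HBr, MeOH, rt) into {[(4aR,8aS)-1,1,3,6-tetramethyl-1,4,4a,7,8,8a-hexahydronaphthalen-2-yl]methyl}triphenylphosphonium bromide F6.
- Wittig reaction of the ylide of F6 (NaHMDS, THF, −78 °C) with F3 gives methyl (2R)-2-[(3R,6S)-6-methyl-6-{2-[(4aR,8aS)-1,1,3,6-tetramethyl-1,4,4a,7,8,8a-hexahydronaphthalen-2-yl]ethenyl}-1,2-dioxan-3-yl]propanoate F7 as an E/Z mixture.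
- Diimide (potassium azodicarboxylate, AcOH, MeOH, 0 °C to rt) reduces only the new disubstituted alkene and gives 40.

Further compounds
F1 | step 9 | trimethyl{[(3S)-3-(2,4-dimethyl-3-oxopent-4-en-2-yl)-6-methylcyclohexa-1,5-dien-1-yl]oxy}silane | CC1=CC[C@@H](C=C1O[Si](C)(C)C)C(C)(C)C(=O)C(C)=C
F2 | step 22 | tert-butyl{[(2S,3R)-3-hydroperoxy-2-methyl-5-[(2R)-2-methyloxetan-2-yl]pentyl]oxy}diphenylsilane | C[C@H]([C@H](OO)CC[C@]1(C)CCO1)CO[Si](c2ccccc2)(c3ccccc3)C(C)(C)C
F3 | step 29 | methyl (2R)-2-[(3R,6S)-6-formyl-6-methyl-1,2-dioxan-3-yl]propanoate | COC(=O)[C@H](C)[C@H]1CC[C@@](C)(C=O)OO1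
F4 | step 29 | methyl (4aR,8aS)-1,1,3,6-tetramethyl-1,4,4a,7,8,8a-hexahydronaphthalene-2-carboxylate | COC(=O)C1=C(C)C[C@@H]2C=C(C)CC[C@@H]2C1(C)C
F5 | step 29 | [(4aR,8aS)-1,1,3,6-tetramethyl-1,4,4a,7,8,8a-hexahydronaphthalen-2-yl]methanol | OCC1=C(C)C[C@@H]2C=C(C)CC[C@@H]2C1(C)C
F6 | step 29 | {[(4aR,8aS)-1,1,3,6-tetramethyl-1,4,4a,7,8,8a-hexahydronaphthalen-2-yl]methyl}triphenylphosphonium bromide | [Br-].C(C1=C(C)C[C@@H]2C=C(C)CC[C@@H]2C1(C)C)[P+](c3ccccc3)(c4ccccc4)c5ccccc5
F7 | step 29 | methyl (2R)-2-[(3R,6S)-6-methyl-6-{2-[(4aR,8aS)-1,1,3,6-tetramethyl-1,4,4a,7,8,8a-hexahydronaphthalen-2-yl]ethenyl}-1,2-dioxan-3-yl]propanoate (E/Z mixture) | COC(=O)[C@H](C)[C@H]1CC[C@@](C)(C=CC2=C(C)C[C@@H]3C=C(C)CC[C@@H]3C2(C)C)OO1
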